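**Assumption:** The SMILES has no stereodescriptor. The only stereogenic element is the hindered C5–C1′ biaryl axis. I plan for one defined atropo-enantiomer, written as (M): viewed along the axis, the shortest turn from C6 to C8a′ is counter-clockwise. The (P)-form needs only the enantiomeric Cp ligand in Step 10. Plain SMILES cannot encode the axis, so the descriptor is given in the names.

## Retrosynthetic overview
1. Target 15 comes from double O-debenzylation of bis-benzyl ether 14.
2. 14 comes from the new step, an atroposelective Rh(III) C–H activation/[4+2] annulation of the stereolabile biaryl oxime ester 12 with benzyl propargyl ether 13. It forms C4–C4a and C3–N, builds the pyridine ring, and locks the axis by dynamic kinetic resolution.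
3. 12 comes from biaryl ketone 10, made by Suzuki coupling of naphthyl bromide 6 with arylboronate 9 (from 2′,4′-dimethoxyacetophenone).
4. 6 comes from 8-methoxy-3-methyl-1-naphthol 4, made by directed ortho-metalation/methallylation and anionic annulation of N,N-diethyl-2-methoxybenzamide.
5. Ring order: second naphthalene ring (Step 2), then the biaryl bond (Step 7), then the pyridine ring last (Step 10).

## Route

**Step 1**
Reactants: 1 N,N-diethyl-2-methoxybenzamide; 2 3-bromo-2-methylprop-1-ene (methallyl bromide)
Product: 3 N,N-diethyl-2-methoxy-6-(2-methylprop-2-en-1-yl)benzamide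
Conditions: s-BuLi, TMEDA, THF, −78 °C; MgBr2·OEt2; then 2, −78 °C → rt
Reagents that add atoms: none (both partners are numbered reactants)
Why: In this directed ortho-metalation the CONEt2 group outranks OMe, so lithiation occurs at C6, and the derived aryl-magnesium species is allylated cleanly.

**Step 2**
Reactants: 3
Product: 4 8-methoxy-3-methylnaphthalen-1-ol
Conditions: LDA (2.5 equiv), THF, −78 °C → rt; aq NH4Cl
Reagents that add atoms: none
Why: In this anionic o-allylbenzamide annulation the benzylic/allylic anion attacks the adjacent amide through its terminal carbon, and loss of Et2NH with tautomerisation gives the naphthol with OH peri to OMe and Me at C3.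

**Step 3**
Reactants: 4
Product: 5 1-(benzyloxy)-8-methoxy-3-methylnaphthalene
Conditions: BnBr, K2CO3, cat. TBAI, DMF, 60 °C
Reagents that add atoms: benzyl bromide, BrCc1ccccc1
Why: Williamson etherification installs a benzyl group that survives Pd and Rh catalysis and can be removed later without touching the aryl methyl ethers.

**Step 4**
Reactants: 5
Product: 6 4-(benzyloxy)-1-bromo-5-methoxy-2-methylnaphthalene
Conditions: NBS (1.0 equiv), MeCN, −20 → 0 °C, dark
Reagents that add atoms: N-bromosuccinimide, O=C1CCC(=O)N1Br
Why: Electrophilic aromatic bromination goes to the carbon that is para to OBn and ortho to CH3, because the site para to OMe lacks the methyl activation and C2 is flanked on both sides.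

**Step 5**
Reactants: 7 1-(2,4-dimethoxyphenyl)ethan-1-one
Product: 8 1-(5-bromo-2,4-dimethoxyphenyl)ethan-1-one
Conditions: NBS, MeCN, rt
Reagents that add atoms: N-bromosuccinimide, O=C1CCC(=O)N1Br
Why: Electrophilic aromatic bromination occurs at C5, which is para to 2-OMe, ortho to 4-OMe and meta to acetyl, while C3 is crowded between the two OMe groups.

**Step 6**
Reactants: 8
Product: 9 1-[2,4-dimethoxy-5-(4,4,5,5-tetramethyl-1,3,2-dioxaborolan-2-yl)phenyl]ethan-1-one
Conditions: B2pin2, Pd(dppf)Cl2, KOAc, dioxane, 90 °C
Reagents that add atoms: bis(pinacolato)diboron, CC1(C)OB(OC1(C)C)B1OC(C)(C)C(C)(C)O1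
Why: Miyaura borylation tolerates the ketone, whereas a lithiation route would not.

**Step 7**
Reactants: 6; 9
Product: 10 1-{5-[4-(benzyloxy)-5-methoxy-2-methylnaphthalen-1-yl]-2,4-dimethoxyphenyl}ethan-1-one (racemic, tri-ortho axis that rotates on heating)
Conditions: Pd(OAc)2, SPhos, K3PO4, toluene/H2O 10:1, 100 °C
Reagents that add atoms: none
Why: Suzuki–Miyaura coupling to a tri-ortho-substituted biaryl is routine with a bulky dialkylbiarylphosphine, and no stereocontrol is needed at this stage.

**Step 8**
Reactants: 10
Product: 11 the (E)-oxime of 10
Conditions: NH2OH·HCl, pyridine, EtOH, 80 °C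
Reagents that add atoms: hydroxylamine hydrochloride, NO.Cl
Why: Oxime condensation favours the E isomer (OH anti to the aryl group), which points the nitrogen lone pair at the only free ortho C–H.

**Step 9**
Reactants: 11
Product: 12 the (E)-O-pivaloyl oxime of 10
Conditions: PivCl, Et3N, cat. DMAP, CH2Cl2, 0 °C → rt
Reagents that add atoms: pivaloyl chloride, CC(C)(C)C(=O)Cl
Why: O-acylation turns the oxime into a combined directing group and internal oxidant through its N–OPiv bond.

**Step 10 (key step)**
Reactants: 12; 13 benzyl propargyl ether (3-benzyloxyprop-1-yne)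
Product: 14 (M)-5-[4-(benzyloxy)-5-methoxy-2-methylnaphthalen-1-yl]-3-[(benzyloxy)methyl]-6,8-dimethoxy-1-methylisoquinoline
Conditions: Cp^xRh(C2H4)2 (5 mol %; Cp^x = binaphthyl-fused cyclopentadienyl with 3,3′-OMe groups, of the enantiomeric series that gives the planned atropisomer), (BzO)2 (5 mol %), CsOPiv (0.3 equiv), PivOH (1 equiv), DCE/TFE 4:1, 90 °C, sealed tube; 13 (1.5 equiv) added over 12 h. The sense of induction is checked by ECD.
Reagents that add atoms: none (PivOH is lost)
Why: Proposed new method: an atroposelective "peri-locking" C–H annulation under dynamic kinetic resolution, in which the only free ortho C–H of 12 (future C4a) sits next to the axis, so pivalate-assisted concerted metalation–deprotonation (CMD) gives two diastereomeric five-membered rhodacycles that differ in whether the 2′-Me edge or the C8′–H/benzo edge of the perpendicular naphthyl faces the chiral Cp; metalation is reversible with PivOH present and free 12 rotates within minutes at 90 °C (estimated ΔG‡ about 25–28 kcal/mol), so the two rhodacycles equilibrate (Curtin–Hammett) and the matched one undergoes irreversible insertion of the slowly fed terminal alkyne (aryl to the CH terminus, Rh to the substituted carbon), which places carbon at C4a and freezes the axis, after which C–N bond formation with N–O cleavage releases the isoquinoline (C4–H, C3–CH2OBn) and regenerates Rh(III); the binaphthyl-like product axis (ΔG‡ above 33 kcal/mol) does not racemise, the flanked nitrogen binds Rh only weakly, and the 1,2-disubstituted Cp^x is less crowded at the metal than Cp*; the closest known reaction types are the racemic Cp*Rh(III)/Cp*Co(III) oxime-ester plus alkyne isoquinoline synthesis (terminal alkynes give 3-substituted 4-H products) and the Cp^xRh(III) atroposelective C–H functionalisation of labile 1-aryl-isoquinolines, and what has not been shown is ring annulation that locks an axis peri to the new ring with the directing group and the axis on the same arene.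

**Step 11**
Reactants: 14
Product: 15 (M)-ancistrobenomine A, (M)-4-[3-(hydroxymethyl)-6,8-dimethoxy-1-methylisoquinolin-5-yl]-8-methoxy-3-methylnaphthalen-1-ol
Conditions: BCl3 (6 equiv), C6HMe5 (6 equiv), CH2Cl2, −78 → −40 °C; MeOH, aq NaHCO3
Reagents that add atoms: none
Why: Lewis-acid debenzylation with a cation scavenger cleaves both the aryl and alkyl benzyl ethers at low temperature, leaving the three aryl methyl ethers and the axis untouched.

## Compound list
Number | Name | SMILES | Role
--- | --- | --- | ---
1 | N,N-diethyl-2-methoxybenzamide | CCN(CC)C(=O)c1ccccc1OC | starting material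
2 | 3-bromo-2-methylprop-1-ene | C=C(C)CBr | starting material
3 | N,N-diethyl-2-methoxy-6-(2-methylallyl)benzamide | CCN(CC)C(=O)c1c(OC)cccc1CC(C)=C | intermediate
4 | 8-methoxy-3-methylnaphthalen-1-ol | COc1cccc2cc(C)cc(O)c12 | intermediate
5 | 1-(benzyloxy)-8-methoxy-3-methylnaphthalene | COc1cccc2cc(C)cc(OCc3ccccc3)c12 | intermediate
6 | 4-(benzyloxy)-1-bromo-5-methoxy-2-methylnaphthalene | COc1cccc2c(Br)c(C)cc(OCc3ccccc3)c12 | intermediate
7 | 1-(2,4-dimethoxyphenyl)ethan-1-one | CC(=O)c1ccc(OC)cc1OC | starting material
8 | 1-(5-bromo-2,4-dimethoxyphenyl)ethan-1-one | CC(=O)c1cc(Br)c(OC)cc1OC | intermediate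
9 | 5-Bpin-2,4-dimethoxyacetophenone | CC(=O)c1cc(B2OC(C)(C)C(C)(C)O2)c(OC)cc1OC | intermediate
10 | biaryl ketone (rac, labile axis) | CC(=O)c1cc(-c2c(C)cc(OCc3ccccc3)c3c(OC)cccc23)c(OC)cc1OC | intermediate
11 | (E)-oxime of 10 (rac axis) | C/C(=N\O)c1cc(-c2c(C)cc(OCc3ccccc3)c3c(OC)cccc23)c(OC)cc1OC | intermediate
12 | (E)-O-pivaloyl oxime of 10 (rac axis) | C/C(=N\OC(=O)C(C)(C)C)c1cc(-c2c(C)cc(OCc3ccccc3)c3c(OC)cccc23)c(OC)cc1OC | intermediate
13 | benzyl propargyl ether | C#CCOCc1ccccc1 | starting material
14 | (M)-O,O′-dibenzyl-ancistrobenomine A | COc1cc(OC)c2c(C)nc(COCc3ccccc3)cc2c1-c1c(C)cc(OCc2ccccc2)c2c(OC)cccc12 | intermediate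
15 | (M)-ancistrobenomine A | COc1cc(OC)c2c(C)nc(CO)cc2c1-c1c(C)cc(O)c2c(OC)cccc12 | target

## Summary
**Total steps:** 11.
**Longest linear sequence:** 9 (Steps 1–4, then 7–11).

**Three steps most likely to fail**
1. **Step 10 (new step).**
   - Risks: slow metalation at the C–H flanked by the naphthyl group, β-alkoxy elimination to an allene after insertion, and modest ee at 90 °C.
   - Fallback (known chemistry), ring first and axis second:
     - Run the established Cp*Co(III)/Cp*Rh(III) annulation of 2′,4′-dimethoxyacetophenone O-pivaloyl oxime with 13. This gives 3-(benzyloxymethyl)-6,8-dimethoxy-1-methylisoquinoline.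
     - Brominate at C5 with NBS.
     - Couple with the boronic acid from 6 (n-BuLi, then B(OiPr)3) in an asymmetric Suzuki–Miyaura reaction using Pd and a P-chiral dihydrobenzooxaphosphole monophosphine.
     - Remove the residual minor atropisomer on a chiral phase, then carry out Step 11.
2. **Step 4 (bromination regiochemistry).**
   - Risk: bromination at C1 competes with the site para to OMe.
   - Fallback: change the controlling group and the order. Brominate free naphthol 4, where the OH makes the methyl-bearing ring decisively more nucleophilic and C2 is blocked on both sides, and then benzylate to reach 6.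
3. **Step 11 (global debenzylation).**
   - Risks: loss of the peri 5′-OMe through boron chelation, and C-benzylation of the electron-rich rings.
   - Fallback: change the protecting-group plan. Use an isopropyl ether on the naphthol (2-bromopropane in Step 3, cleaved with BCl3 at 0 °C). Use TBS propargyl ether in Step 10 (cleaved with TBAF). This gives two orthogonal, separately controllable deprotections.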